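## Retrosynthetic overview

1. Target 27 comes from bis-lactone 23 by lactone reduction, ester formation and acetal hydrolysis; 23 comes from a visible-light, electron-catalysed [4+2] homodimerisation of two molecules of trienylidene lactone 22 (forms ring C), with the cis-fused lactone fixing the facial bias.
2. Monomer 22 comes from lactone 16 and dienal 19 (aldol/elimination); 19 from 6-methylhept-5-en-2-one (enol triflate, Heck); the Z-enal (carried as its acetal) from the isopropenyl group by allylic oxidation and alkene migration.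
3. Lactone 13 comes from β-hydroxy ketone 10 (enolate alkylation, hydroxyl-directed reduction); ring B from rhodium-catalysed hydroacylation of pentenal 9; the tertiary alcohol from directed epoxidation and hydride opening.
4. The quaternary spiro carbon comes from deconjugative α-allylation of enal 4, made by one-carbon homologation of 6-(3-chloropropyl)carvone 2, itself from (S)-carvone 1.
5. Ring order: ring A (purchased) → ring B → temporary lactone ring → ring C (dimerisation).

Assumption: simple purchasable reagents are not numbered (numbers go to the three purchased building blocks and all intermediates); locants C-1 to C-10 refer to the spiro[4.5]decane core (C-1 carbinol/ketone carbon of ring B, C-2 its side-chain neighbour, C-5 spiro carbon, C-6 C(CH3)(OH), C-9 carbon bearing isopropenyl or the enal, C-10 carbon bearing the three-carbon chain).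

## Route

Step 1
Reactants: 1 (S)-(+)-carvone
Product: 2 (5S,6R)-6-(3-chloropropyl)-2-methyl-5-(prop-1-en-2-yl)cyclohex-2-en-1-one
Conditions: LiN(iPr)2, THF, −78 °C; ICH2CH2CH2Cl, DMPU, −78 → −20 °C
Reagents that add atoms: 1-chloro-3-iodopropane (ClCCCI)
Why: Kinetic deprotonation at C-6 gives the cross-conjugated lithium dienolate, which is alkylated by the iodide end of the dihalide on the face opposite the isopropenyl group (trans-selective α′-alkylation of carvone), so the purchased stereocentre sets the chain-bearing one.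

Step 2
Reactants: 2 (5S,6R)-6-(3-chloropropyl)-2-methyl-5-(prop-1-en-2-yl)cyclohex-2-en-1-one
Product: 4 (5S,6R)-6-(3-chloropropyl)-2-methyl-5-(prop-1-en-2-yl)cyclohex-1-ene-1-carbaldehyde, via methyl enol ether 3 (not isolated)
Conditions: MeOCH2PPh3Cl, KN(SiMe3)2, THF, 0 °C → rt; then 1 M HCl, THF/H2O, rt
Reagents that add atoms: (methoxymethyl)triphenylphosphonium chloride (COC[P+](c1ccccc1)(c1ccccc1)c1ccccc1.[Cl-]); water (O)
Why: Wittig methoxymethylenation of the hindered enone and acid hydrolysis of the dienol ether (one-carbon homologation) give the thermodynamically favoured tetrasubstituted conjugated enal without touching the adjacent stereocentre.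

Step 3
Reactants: 4 (5S,6R)-6-(3-chloropropyl)-2-methyl-5-(prop-1-en-2-yl)cyclohex-1-ene-1-carbaldehyde
Product: 6 [1-allyl-6-(3-chloropropyl)-2-methyl-5-(prop-1-en-2-yl)cyclohex-2-en-1-yl]methanol (CH2OH cis and allyl trans to the chloropropyl chain), via allyl aldehyde 5 (not isolated)
Conditions: KOtBu, THF/t-BuOH, −40 °C; allyl bromide, −40 → 0 °C; then MeOH, NaBH4, 0 °C
Reagents that add atoms: allyl bromide (C=CCBr)
Why: Deconjugative α-alkylation of the potassium dienolate creates the quaternary carbon: allylic 1,3-strain with the enolate oxygen forces the neighbouring chloropropyl chain axial, so allyl bromide enters trans to it, and NaBH4 then reduces the neopentyl aldehyde; any exocyclic-alkene isomer converges on diol 8 in step 5.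

Step 4
Reactants: 6 [1-allyl-6-(3-chloropropyl)-2-methyl-5-(prop-1-en-2-yl)cyclohex-2-en-1-yl]methanol
Product: 7 2,3-epoxide of 6 (oxirane oxygen cis to CH2OH)
Conditions: VO(acac)2 (5 mol %), t-BuOOH, CH2Cl2, 0 °C → rt
Reagents that add atoms: tert-butyl hydroperoxide (CC(C)(C)OO)
Why: Hydroxyl-directed vanadium-catalysed epoxidation of the homoallylic alcohol delivers oxygen to the trisubstituted ring alkene on the face of the CH2OH group and leaves the allyl and isopropenyl groups alone.

Step 5
Reactants: 7 2,3-epoxide of 6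
Product: 8 2-allyl-3-(3-chloropropyl)-2-(hydroxymethyl)-1-methyl-4-(prop-1-en-2-yl)cyclohexan-1-ol (OH; CH2OH; chloropropyl mutually cis)
Conditions: LiAlH4, Et2O, 0 °C → rt
Reagents that add atoms: none
Why: Hydride opens the trisubstituted epoxide at its less substituted carbon (SN2, trans-diaxial opening), leaving the tertiary alcohol cis to CH2OH; the primary alkyl chloride is essentially inert to LiAlH4 in ether at this temperature.

Step 6
Reactants: 8 2-allyl-3-(3-chloropropyl)-2-(hydroxymethyl)-1-methyl-4-(prop-1-en-2-yl)cyclohexan-1-ol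
Product: 9 1-allyl-6-(3-chloropropyl)-2-hydroxy-2-methyl-5-(prop-1-en-2-yl)cyclohexane-1-carbaldehyde
Conditions: Dess–Martin periodinane, CH2Cl2, 0 °C → rt
Reagents that add atoms: none
Why: Dess–Martin oxidation converts only the primary alcohol (the tertiary one cannot be oxidised), and the quaternary α-carbon rules out epimerisation or elimination.

Step 7
Reactants: 9 1-allyl-6-(3-chloropropyl)-2-hydroxy-2-methyl-5-(prop-1-en-2-yl)cyclohexane-1-carbaldehyde
Product: 10 10-(3-chloropropyl)-6-hydroxy-6-methyl-9-(prop-1-en-2-yl)spiro[4.5]decan-1-one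
Conditions: [Rh(dppe)]ClO4 (5 mol %), CH2Cl2, rt
Reagents that add atoms: none
Why: Intramolecular hydroacylation of the 4-pentenal unit by cationic monovalent rhodium closes ring B as a spiro-cyclopentanone (five-membered closure onto allyl is favoured over six-membered closure onto isopropenyl) and creates no new stereocentre.

Step 8
Reactants: 10 10-(3-chloropropyl)-6-hydroxy-6-methyl-9-(prop-1-en-2-yl)spiro[4.5]decan-1-one
Product: 11 methyl 2-[10-(3-chloropropyl)-6-hydroxy-6-methyl-1-oxo-9-(prop-1-en-2-yl)spiro[4.5]decan-2-yl]acetate (C-2 arm on the ring B face of C-10)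
Conditions: LiN(iPr)2 (2.2 equiv), THF, −78 °C; BrCH2CO2Me, −78 → −40 °C
Reagents that add atoms: methyl bromoacetate (COC(=O)CBr)
Why: Alkylation of the alkoxide–enolate dianion at the only enolisable position (C-2) occurs on the face away from the quaternary C-6 alkoxide, i.e. cis to C-10; this centre is epimerisable, so the minor epimer can be recycled by equilibration.

Step 9
Reactants: 11 methyl 2-[10-(3-chloropropyl)-6-hydroxy-6-methyl-1-oxo-9-(prop-1-en-2-yl)spiro[4.5]decan-2-yl]acetate
Product: 13 cis-fused γ-lactone on ring B (C-1 oxygen acylated by the C-2 CH2C(=O) arm; 6-OH; 9-isopropenyl; 10-chloropropyl), via hydroxy ester 12 (not isolated)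
Conditions: Me4NBH(OAc)3, MeCN/AcOH, −20 °C; then PPTS (cat.), toluene, 60 °C
Reagents that add atoms: none
Why: Hydroxyl-directed (Evans–Saksena) reduction: the C-6 alkoxyborohydride delivers hydride intramolecularly to the C-1 ketone from the C-6 side, so the new OH lies on the face of C-10 and cis to the C-2 arm, and acid then closes the cis-fused lactone.

Step 10
Reactants: 13 cis-fused γ-lactone
Product: 14 lactone 13 in which C-9 carries a 1-formylvinyl group C(=CH2)CHO
Conditions: SeO2, 1,4-dioxane, 80 °C
Reagents that add atoms: selenium dioxide (O=[Se]=O)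
Why: Riley allylic oxidation (ene reaction then [2,3]-shift) of the only alkene oxidises the isopropenyl methyl group to the aldehyde.

Step 11
Reactants: 14 lactone with the 1-formylvinyl group
Product: 15 lactone in which C-9 carries the exocyclic (Z)-C(CH3)CHO unit (CHO cis to C-10)
Conditions: RhCl3·3H2O (5 mol %), EtOH, 70 °C
Reagents that add atoms: none
Why: Rhodium-hydride double-bond migration moves the exo-methylene into the tetrasubstituted conjugated position under thermodynamic control, which favours the Z isomer (the small CHO sits cis to the substituted C-10, minimising allylic 1,3-strain); the carvone stereocentre is erased here after relaying its information.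

Step 12
Reactants: 15 Z-enal lactone
Product: 16 dimethyl acetal of 15
Conditions: HC(OMe)3, PPTS (cat.), MeOH, rt
Reagents that add atoms: trimethyl orthoformate (COC(OC)OC)
Why: Acid-catalysed acetalisation masks the enal for the base and hydride steps and makes it redox-silent in step 16, without changing the alkene geometry.

Step 13
Reactants: 17 6-methylhept-5-en-2-one
Product: 18 6-methylhepta-1,5-dien-2-yl trifluoromethanesulfonate
Conditions: LiN(iPr)2, THF, −78 °C; PhNTf2, −78 °C → rt
Reagents that add atoms: N-phenylbis(trifluoromethanesulfonimide) (O=S(=O)(N(c1ccccc1)S(=O)(=O)C(F)(F)F)C(F)(F)F)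
Why: Kinetic deprotonation at the methyl group and O-sulfonylation give the terminal enol triflate.

Step 14
Reactants: 18 6-methylhepta-1,5-dien-2-yl trifluoromethanesulfonate
Product: 19 (2E)-8-methyl-4-methylidenenona-2,7-dienal
Conditions: acrolein, Pd(OAc)2 (5 mol %), PPh3 (10 mol %), Et3N, DMF, 60 °C
Reagents that add atoms: acrolein (C=CC=O)
Why: Mizoroki–Heck vinylation of acrolein by the vinyl triflate gives the E-dienal through syn β-hydride elimination.

Step 15
Reactants: 16 dimethyl acetal lactone; 19 (2E)-8-methyl-4-methylidenenona-2,7-dienal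
Product: 22 monomer: lactone 16 bearing at its α-carbon an exocyclic (E)-alkylidene =CH–CH=CH–C(=CH2)CH2CH2CH=C(CH3)2 (chain trans to the lactone C=O), via aldol adduct 20 (not isolated), via mesylate 21 (not isolated)
Conditions: LiN(iPr)2 (2.2 equiv), THF, −78 °C; 19; AcOH; then MsCl, Et3N, CH2Cl2, 0 °C; DBU, rt
Reagents that add atoms: none
Why: Aldol addition of the lactone enolate to the dienal followed by E1cB elimination of the secondary mesylate gives the thermodynamically preferred E-alkylidene lactone; the tertiary alcohol is not mesylated.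

Step 16
Reactants: 22 monomer trienylidene lactone (two molecules; one serves as the diene, the other as the dienophile)
Product: 23 bis-lactone dimer: cyclohexene ring C whose quaternary carbon carries a 4-methylpent-3-enyl group and the (1E,3E)-dienyl arm of the first lactone unit; the alkene carbon carries the second 4-methylpent-3-enyl group; the adjacent CH carries the alkylidene of the second lactone unit trans to the first arm
Conditions: fac-Ir(ppy)3 (1 mol %), MeCN (0.3 M in 22), 450 nm LEDs, Ar, −10 °C
Reagents that add atoms: second molecule of monomer 22 (ClCCC[C@@H]1/C(=C(/C)C(OC)OC)CC[C@](C)(O)[C@@]12CC[C@H]3/C(=C\C=C\C(=C)CCC=C(C)C)C(=O)O[C@@H]23)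
Why: Proposed new method: photoexcited fac-Ir(ppy)3 reduces one molecule of the trienyl lactone (about −1.8 V vs SCE) to its radical anion, which adds through its unsubstituted terminal CH2 to the terminal CH2 of a second, neutral molecule of 22; the distonic radical anion closes the six-membered ring between the fully substituted carbon of one unit and the diene terminus of the other, and the less easily reduced product dienoate radical anion hands its electron on (chain transfer to fresh monomer or return to the oxidised iridium complex), an electron-catalysed [4+2] homodimerisation in which all atoms of both monomers end up in 23; the planar cis-fused lactone places the ring B CH2 next to C-2 over one face of the diene terminus so the partner adds to the convex face, and the two bulky arms settle trans-diequatorial, which sets both new stereocentres; closest known chemistry is the visible-light radical-anion [2+2] and hetero-Diels–Alder cycloaddition of enones, cathodic hydrodimerisation of activated olefins and hole-catalysed Diels–Alder dimerisation of dienes.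

Step 17
Reactants: 23 bis-lactone dimer
Product: 24 hexaol bis(dimethyl acetal) dichloride (each lactone opened to the 2-alkylidene-1,4-diol: allylic CH2OH and ring B secondary OH)
Conditions: iBu2AlH (12 equiv), CH2Cl2, −78 → 0 °C; aq. potassium sodium tartrate (KNaC4H4O6)
Reagents that add atoms: none
Why: iBu2AlH reduces both α-alkylidene lactones by 1,2-hydride addition through the lactols to the diols, while acetals, alkyl chlorides and the polyene are untouched.

Step 18
Reactants: 24 hexaol bis(dimethyl acetal) dichloride; 25 tetradecanoic acid (2.4 equiv in total; two molecules are incorporated)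
Product: 27 CNP0458412.1 (target), via bis-acetal diester 26 (not isolated)
Conditions: 25 (2.4 equiv), Cs2CO3 (2.4 equiv), NaI (cat.), DMF, 55 °C; then aq. oxalic acid, THF, rt
Reagents that add atoms: tetradecanoic acid, second equivalent (CCCCCCCCCCCCCC(=O)O); water (O)
Why: SN2 O-alkylation of two equivalents of caesium tetradecanoate by the two primary chlorides (iodide catalysis) installs both esters without acylating any free alcohol, and the mildly acidic work-up hydrolyses the two conjugated dimethyl acetals to the Z-enals only after the basic step, so the γ-stereocentre is not exposed to base as a free enal.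

## Compound list

1 | (S)-(+)-carvone, (5S)-2-methyl-5-(prop-1-en-2-yl)cyclohex-2-en-1-one | C1[C@@H](C(C)=C)CC=C(C)C1=O | starting material
2 | (5S,6R)-6-(3-chloropropyl)-2-methyl-5-(prop-1-en-2-yl)cyclohex-2-en-1-one (chain trans to isopropenyl) | ClCCC[C@@H]1[C@@H](C(C)=C)CC=C(C)C1=O | intermediate
3 | methyl enol ether: 5-(3-chloropropyl)-6-(methoxymethylidene)-1-methyl-4-(prop-1-en-2-yl)cyclohex-1-ene, E/Z mixture | ClCCC[C@@H]1[C@@H](C(C)=C)CC=C(C)C1=COC | intermediate
4 | (5S,6R)-6-(3-chloropropyl)-2-methyl-5-(prop-1-en-2-yl)cyclohex-1-ene-1-carbaldehyde | ClCCC[C@@H]1[C@@H](C(C)=C)CCC(C)=C1C=O | intermediate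
5 | allyl aldehyde: 1-allyl-6-(3-chloropropyl)-2-methyl-5-(prop-1-en-2-yl)cyclohex-2-ene-1-carbaldehyde (CHO cis, allyl trans to chloropropyl) | ClCCC[C@@H]1[C@@H](C(C)=C)CC=C(C)[C@@]1(C=O)CC=C | intermediate
6 | [1-allyl-6-(3-chloropropyl)-2-methyl-5-(prop-1-en-2-yl)cyclohex-2-en-1-yl]methanol (CH2OH cis to chloropropyl) | ClCCC[C@@H]1[C@@H](C(C)=C)CC=C(C)[C@@]1(CO)CC=C | intermediate
7 | 2,3-epoxide of 6, oxirane oxygen cis to CH2OH | ClCCC[C@@H]1[C@@H](C(C)=C)C[C@@H]2O[C@]2(C)[C@@]1(CO)CC=C | intermediate
8 | 2-allyl-3-(3-chloropropyl)-2-(hydroxymethyl)-1-methyl-4-(prop-1-en-2-yl)cyclohexan-1-ol (OH, CH2OH, chloropropyl mutually cis; isopropenyl trans to chloropropyl) | ClCCC[C@@H]1[C@@H](C(C)=C)CC[C@](C)(O)[C@@]1(CO)CC=C | intermediate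
9 | 1-allyl-6-(3-chloropropyl)-2-hydroxy-2-methyl-5-(prop-1-en-2-yl)cyclohexane-1-carbaldehyde (CHO, OH, chloropropyl mutually cis) | ClCCC[C@@H]1[C@@H](C(C)=C)CC[C@](C)(O)[C@@]1(C=O)CC=C | intermediate
10 | 10-(3-chloropropyl)-6-hydroxy-6-methyl-9-(prop-1-en-2-yl)spiro[4.5]decan-1-one (C-1, 6-OH and 10-chain on the same face of ring A) | ClCCC[C@@H]1[C@@H](C(C)=C)CC[C@](C)(O)[C@@]12CCCC2=O | intermediate
11 | methyl 2-[10-(3-chloropropyl)-6-hydroxy-6-methyl-1-oxo-9-(prop-1-en-2-yl)spiro[4.5]decan-2-yl]acetate (C-2 arm on the ring B face of C-10) | ClCCC[C@@H]1[C@@H](C(C)=C)CC[C@](C)(O)[C@@]12CC[C@@H](CC(=O)OC)C2=O | intermediate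
12 | hydroxy ester: methyl 2-[10-(3-chloropropyl)-1,6-dihydroxy-6-methyl-9-(prop-1-en-2-yl)spiro[4.5]decan-2-yl]acetate (1-OH cis to the C-2 arm and to C-10) | ClCCC[C@@H]1[C@@H](C(C)=C)CC[C@](C)(O)[C@@]12CC[C@@H](CC(=O)OC)[C@H]2O | intermediate
13 | cis-fused γ-lactone of 12 (C-1 oxygen to the C-2 CH2C(=O) arm; 6-OH, 9-isopropenyl, 10-(3-chloropropyl)) | ClCCC[C@@H]1[C@@H](C(C)=C)CC[C@](C)(O)[C@@]12CC[C@H]3CC(=O)O[C@@H]23 | intermediate
14 | lactone 13 with the C-9 isopropenyl oxidised to C(=CH2)CHO | ClCCC[C@@H]1[C@@H](C(=C)C=O)CC[C@](C)(O)[C@@]12CC[C@H]3CC(=O)O[C@@H]23 | intermediate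
15 | lactone with exocyclic (Z)-C(CH3)CHO at C-9 (CHO cis to C-10) | ClCCC[C@@H]1/C(=C(/C)C=O)CC[C@](C)(O)[C@@]12CC[C@H]3CC(=O)O[C@@H]23 | intermediate
16 | dimethyl acetal of 15 | ClCCC[C@@H]1/C(=C(/C)C(OC)OC)CC[C@](C)(O)[C@@]12CC[C@H]3CC(=O)O[C@@H]23 | intermediate
17 | 6-methylhept-5-en-2-one | CC(=O)CCC=C(C)C | starting material
18 | 6-methylhepta-1,5-dien-2-yl trifluoromethanesulfonate | C=C(OS(=O)(=O)C(F)(F)F)CCC=C(C)C | intermediate
19 | (2E)-8-methyl-4-methylidenenona-2,7-dienal | O=C/C=C/C(=C)CCC=C(C)C | intermediate
20 | aldol adduct of 16 (lactone α-carbon) and 19, mixture at the two new centres | ClCCC[C@@H]1/C(=C(/C)C(OC)OC)CC[C@](C)(O)[C@@]12CC[C@H]3C(C(O)/C=C/C(=C)CCC=C(C)C)C(=O)O[C@@H]23 | intermediate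
21 | methanesulfonate of 20 | ClCCC[C@@H]1/C(=C(/C)C(OC)OC)CC[C@](C)(O)[C@@]12CC[C@H]3C(C(OS(C)(=O)=O)/C=C/C(=C)CCC=C(C)C)C(=O)O[C@@H]23 | intermediate
22 | monomer: (E)-α-[(2E)-8-methyl-4-methylidenenona-2,7-dienylidene] lactone of 16 | ClCCC[C@@H]1/C(=C(/C)C(OC)OC)CC[C@](C)(O)[C@@]12CC[C@H]3/C(=C\C=C\C(=C)CCC=C(C)C)C(=O)O[C@@H]23 | intermediate
23 | bis-lactone [4+2] dimer of two molecules of 22 (ring C cyclohexene, arms trans, configuration as in the target) | ClCCC[C@@H]1/C(=C(/C)C(OC)OC)CC[C@](C)(O)[C@@]12CC[C@H]3/C(=C\C=C\[C@@]1(CCC=C(C)C)CCC(CCC=C(C)C)=C[C@@H]1/C=C4/C(=O)O[C@@H]5[C@H]4CC[C@]56[C@H](CCCCl)/C(=C(/C)C(OC)OC)CC[C@]6(C)O)C(=O)O[C@@H]23 | intermediate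
24 | hexaol bis(dimethyl acetal) dichloride (target skeleton with Cl in place of each tetradecanoyloxy group and CH(OMe)2 in place of each CHO) | ClCCC[C@@H]1/C(=C(/C)C(OC)OC)CC[C@](C)(O)[C@@]12CC[C@@H](/C(=C\C=C\[C@@]1(CCC=C(C)C)CCC(CCC=C(C)C)=C[C@@H]1/C=C(/CO)[C@@H]1CC[C@]3([C@H](CCCCl)/C(=C(/C)C(OC)OC)CC[C@]3(C)O)[C@@H]1O)CO)[C@H]2O | intermediate
25 | tetradecanoic (myristic) acid | CCCCCCCCCCCCCC(=O)O | starting material
26 | bis-acetal diester: bis(tetradecanoate) of 24 at the two propyl termini | CCCCCCCCCCCCCC(=O)OCCC[C@@H]1/C(=C(/C)C(OC)OC)CC[C@](C)(O)[C@@]12CC[C@@H](/C(=C\C=C\[C@@]1(CCC=C(C)C)CCC(CCC=C(C)C)=C[C@@H]1/C=C(/CO)[C@@H]1CC[C@]3([C@H](CCCOC(=O)CCCCCCCCCCCCC)/C(=C(/C)C(OC)OC)CC[C@]3(C)O)[C@@H]1O)CO)[C@H]2O | intermediate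
27 | CNP0458412.1 | CCCCCCCCCCCCCC(=O)OCCC[C@@H]1/C(=C(/C)C=O)CC[C@](C)(O)[C@@]12CC[C@@H](/C(=C\C=C\[C@@]1(CCC=C(C)C)CCC(CCC=C(C)C)=C[C@@H]1/C=C(/CO)[C@@H]1CC[C@]3([C@H](CCCOC(=O)CCCCCCCCCCCCC)/C(=C(/C)C=O)CC[C@]3(C)O)[C@@H]1O)CO)[C@H]2O | target

## Step count and risks

Total step count: 18. Longest linear sequence: 16 steps (1–12 and 15–18).

Steps most likely to fail:

Step 16, the new radical-anion cyclodimerisation. It may give oligomers, E/Z scrambling, cyclobutane or eight-membered-ring closure, or the cis-arm diastereomer, and the free tertiary alcohol may protonate the chain carrier. The fallback is the thermal Diels–Alder dimerisation of conjugated trienes, which is known chemistry: monomer 22 is heated neat or 2 M in toluene with BHT at 110 °C in a sealed tube, so that two molecules combine as diene and dienophile. The lactone lock supplies the same facial bias and diastereomers are separated by chromatography. It sets out from 22 and comes back at 23, and no compound outside the list is made (F0).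

Step 3, the deconjugative α-allylation. Risks are γ- or O-alkylation, intramolecular attack of the dienolate on the chloropropyl chain, and erosion of the facial selectivity at the quaternary carbon. The fallback replaces enolate chemistry by a sigmatropic route and sets out from ketone 2. Wittig reaction with the ylide from (allyloxymethyl)triphenylphosphonium chloride and KN(SiMe3)2 gives the allyl dienyl ether F1. Heating in xylene at 140 °C (Claisen rearrangement under neutral conditions) gives aldehyde 5, which is reduced in the same flask with NaBH4 in MeOH. The route is rejoined at 6.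

Step 11, the rhodium-hydride alkene migration to the Z-enal. Risks are slow insertion at the hindered acrolein, decarbonylation, and an unfavourable Z/E ratio. The fallback sets out from lactone 13 and uses an oxidative allylic transposition. Acid-catalysed alkene migration (TsOH, benzene, 50 °C) gives the isopropylidene lactone F2. Dye-sensitised photooxygenation (O2, tetraphenylporphyrin, visible light, CH2Cl2, 0 °C; Schenck ene reaction at a methyl group) gives the tertiary allylic hydroperoxide F3. PPh3 reduces it to the tertiary allylic alcohol F4. Pyridinium chlorochromate (C5H5NH[CrO3Cl], CH2Cl2) then effects the Babler–Dauben 1,3-oxidative transposition to the enal, and Z/E equilibration and separation bring the route back at 15.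

## Further compounds

F1 | step 3 | allyl dienyl ether: 6-[(allyloxy)methylidene]-5-(3-chloropropyl)-1-methyl-4-(prop-1-en-2-yl)cyclohex-1-ene, E/Z mixture | ClCCC[C@@H]1[C@@H](C(C)=C)CC=C(C)C1=COCC=C
F2 | step 11 | isopropylidene lactone: lactone 13 with C-9 carrying =C(CH3)2 | ClCCC[C@@H]1C(=C(C)C)CC[C@](C)(O)[C@@]12CC[C@H]3CC(=O)O[C@@H]23
F3 | step 11 | tertiary allylic hydroperoxide: lactone 13 with C-9 carrying OOH and isopropenyl | ClCCC[C@@H]1C(OO)(C(C)=C)CC[C@](C)(O)[C@@]12CC[C@H]3CC(=O)O[C@@H]23
F4 | step 11 | tertiary allylic alcohol: lactone 13 with C-9 carrying OH and isopropenyl | ClCCC[C@@H]1C(O)(C(C)=C)CC[C@](C)(O)[C@@]12CC[C@H]3CC(=O)O[C@@H]23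
F0 | step 16 | none | none
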